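**Plan**

- Retrosynthetic cuts, in order: O4–CH3 ether; C2=C3 (stored as the C1 silyl enol ether); aryl–C(=O) (aryllithium plus lactone); side-chain C–CH3; lactone O4–C(=O); C6–allyl; C6–CH2CO2t-Bu; C4–H (carbonyl reduction).
- Forward: ring A is bought as a cyclohexenone mono-acetal; C6 is built by two enolate alkylations; ring B, a temporary bridged δ-lactone, is closed, methylated and then opened by the aryl nucleophile; the enone and the methyl ether come last.
- Enabling feature: the side-chain carbonyl carbon is 1,5 to O4 and both lie on the same face of ring A (anti to allyl), so they close to a 2-oxabicyclo[3.3.1]nonane (ring B) that serves as acyl donor, O4 protecting group and stereochemical template. Because C6 is quaternary, C1 can be masked only as the C1=C2 enol ether, which is where the enone must return.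
- Stereochemistry: C4 from Ru-catalysed asymmetric transfer hydrogenation; C6 from allylation anti to the C4 silyloxy group, proof-read by lactonisation (only the cis isomer can bridge); the methyl-bearing carbon from exo methylation of the lactone enolate.

Key step: step 9

Remark: ring atoms keep the target numbering throughout (C1 carbonyl, C2=C3, C4 oxygenated, C5 methylene, C6 quaternary); ring A is the carbocycle, ring B the lactone.

**Route**

Step 1
Reactants: 1 1,4-dioxaspiro[4.5]dec-6-en-8-one
Product: 2 (S)-1,4-dioxaspiro[4.5]dec-6-en-8-ol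
Conditions: RuCl(p-cymene)[(S,S)-TsDPEN] (1 mol %), KOH (cat.), i-PrOH, rt
Reagents that add atoms: none
Why: Noyori asymmetric transfer hydrogenation reduces the conjugated ketone 1,2 and sets C4, the alkenyl arm taking the place of the aryl group in the usual model so that the (S,S) ligand should give the (S)-carbinol.

Step 2
Reactants: 2 (S)-1,4-dioxaspiro[4.5]dec-6-en-8-ol
Product: 3 (S)-tert-butyl(1,4-dioxaspiro[4.5]dec-6-en-8-yloxy)dimethylsilane
Conditions: TBSCl, imidazole, DMF, rt
Reagents that add atoms: tert-butyldimethylsilyl chloride, CC(C)(C)[Si](C)(C)Cl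
Why: Standard silylation of a secondary allylic alcohol gives a bulky ether that later steers the C6 alkylation and can be removed for lactonisation.

Step 3
Reactants: 3 (S)-tert-butyl(1,4-dioxaspiro[4.5]dec-6-en-8-yloxy)dimethylsilane
Product: 4 (S)-4-[(tert-butyldimethylsilyl)oxy]cyclohex-2-en-1-one
Conditions: pyridinium p-toluenesulfonate (cat.), acetone/H2O, 40 °C
Reagents that add atoms: water, O
Why: Mild acid-catalysed acetal hydrolysis should unveil the C1 ketone without cleaving the silyl ether or eliminating the γ-silyloxy group.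

Step 4
Reactants: 4 (S)-4-[(tert-butyldimethylsilyl)oxy]cyclohex-2-en-1-one; 5 tert-butyl bromoacetate
Product: 7 tert-butyl 2-[(1R,5S)-5-[(tert-butyldimethylsilyl)oxy]-2-oxocyclohex-3-en-1-yl]acetate, via lithium dienolate 6 (not isolated)
Conditions: LiN(i-Pr)2, THF, −78 °C; then 5, DMPU, −78 to −40 °C
Reagents that add atoms: none
Why: Kinetic α′-deprotonation gives the cross-conjugated dienolate, whose SN2 alkylation (enolate alkylation) should occur mainly anti to the C4 silyloxy group; this C6 centre is planarised again in step 5, so its configuration is immaterial.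

Step 5
Reactants: 7 tert-butyl 2-[(1R,5S)-5-[(tert-butyldimethylsilyl)oxy]-2-oxocyclohex-3-en-1-yl]acetate; 8 allyl bromide
Product: 10 tert-butyl 2-[(1S,5S)-1-allyl-5-[(tert-butyldimethylsilyl)oxy]-2-oxocyclohex-3-en-1-yl]acetate, via lithium enolate 9 (not isolated)
Conditions: LiN(i-Pr)2, THF, −78 °C; then 8, DMPU, −78 to 0 °C
Reagents that add atoms: none
Why: The ketone α-hydrogen at C6 is removed in preference to the ester α-hydrogens, and the tetrasubstituted enolate should be allylated (enolate alkylation) on the face anti to the C4 silyloxy group (axial attack on the half-chair with OTBS pseudo-equatorial), setting quaternary C6 with the acetic arm cis to O4.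

Step 6
Reactants: 10 tert-butyl 2-[(1S,5S)-1-allyl-5-[(tert-butyldimethylsilyl)oxy]-2-oxocyclohex-3-en-1-yl]acetate
Product: 12 (1S,5S)-5-allyl-2-oxabicyclo[3.3.1]non-7-ene-3,6-dione, via hydroxy acid 11 (not isolated)
Conditions: CF3CO2H/CH2Cl2/H2O, rt; evaporate; then EDC·HCl, DMAP (cat.), CH2Cl2, rt; NaHCO3 wash
Reagents that add atoms: none
Why: Acid removes the tert-butyl ester and the silyl ether, and Steglich-type lactonisation ties the carboxyl to O4, which is possible only when the acetic arm and O4 are cis, so any C6 epimer should stay behind as a base-extractable hydroxy acid.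

Step 7
Reactants: 12 (1S,5S)-5-allyl-2-oxabicyclo[3.3.1]non-7-ene-3,6-dione
Product: 14 (1S,4R,5S)-5-allyl-4-methyl-2-oxabicyclo[3.3.1]non-7-ene-3,6-dione, via lithium lactone enolate 13 (not isolated)
Conditions: LiN(SiMe3)2, THF, −78 °C; then MeI, −78 to −40 °C
Reagents that add atoms: iodomethane, CI
Why: The enone cannot enolise (C6 is quaternary and the C4 hydrogen is a bridgehead hydrogen orthogonal to the π system), so only the lactone is deprotonated, and iodomethane should attack the enolate on the exo face of the roof-shaped bicycle (away from the enone bridge, also the thermodynamically preferred position), setting the (R) methyl-bearing centre.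

Step 8
Reactants: 14 (1S,4R,5S)-5-allyl-4-methyl-2-oxabicyclo[3.3.1]non-7-ene-3,6-dione
Product: 16 (1R,4R,5S)-5-allyl-6-[(tert-butyldimethylsilyl)oxy]-4-methyl-2-oxabicyclo[3.3.1]non-6-en-3-one, via copper enolate 15 (not isolated)
Conditions: [(Ph3P)CuH]6, TBSCl, C6H6/THF, rt
Reagents that add atoms: tert-butyldimethylsilyl chloride, CC(C)(C)[Si](C)(C)Cl
Why: Copper hydride conjugate reduction delivers hydride to C3 and the soft copper enolate is O-silylated in situ, storing the C1 carbonyl as its only possible (C1=C2) enol ether; a lithium enolate is avoided because it could acylate itself on the lactone carbonyl that faces C2 across the bicycle.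

Step 9
Reactants: 16 (1R,4R,5S)-5-allyl-6-[(tert-butyldimethylsilyl)oxy]-4-methyl-2-oxabicyclo[3.3.1]non-6-en-3-one; 17 4-bromo-1,2-dimethoxybenzene
Product: 20 (2R)-2-[(1S,5R)-1-allyl-2-[(tert-butyldimethylsilyl)oxy]-5-hydroxycyclohex-2-en-1-yl]-1-(3,4-dimethoxyphenyl)propan-1-one, via 3,4-dimethoxyphenyllithium 18 (not isolated), via lithium lactolate 19 (not isolated)
Conditions: 17, n-BuLi, THF, −78 °C; then 16, THF, −78 °C; AcOH/THF quench at −78 °C
Reagents that add atoms: none
Why: Bromine–lithium exchange reverses the polarity of the aryl carbon of 17, and aryllithium 18 adds to the lactone carbonyl of 16 from the exo face to give the tetrahedral lithium lactolate 19, which should persist at −78 °C and on cold protonation open to the aryl ketone and the free C4 hydroxyl. The closest known reaction type is the mono-addition of an aryllithium to a δ-lactone to give a δ-hydroxy aryl ketone, as used for aryl C-glycosides. No ring is closed: ring B is opened, so the event that forms the aryl–carbonyl bond also hands back O4 for methylation and ends the role of the lactone that fixed the C4/C6 relationship and the methyl-bearing centre. No stereocentre is formed in the isolated product (the lactol carbon of 19 is transient), and the α-centre should survive because its only hydrogen is the hindered endo one and the quench is cold. The selectivity needed is lactone carbonyl over the ring A carbonyl and single over double addition: the first is secured by storing C1 as its TBS enol ether, the second by the persistence of 19 at low temperature, the stoichiometry and the hindered, electron-rich ketone that is set free only on work-up. A radical or acyl-anion union at this carbon was set aside because an acyl radical or acyl-anion equivalent here would cyclise onto the allyl group or the enone.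

Step 10
Reactants: 20 (2R)-2-[(1S,5R)-1-allyl-2-[(tert-butyldimethylsilyl)oxy]-5-hydroxycyclohex-2-en-1-yl]-1-(3,4-dimethoxyphenyl)propan-1-one
Product: 21 (4S,6S)-6-allyl-6-[(2R)-1-(3,4-dimethoxyphenyl)-1-oxopropan-2-yl]-4-hydroxycyclohex-2-en-1-one
Conditions: Pd(OAc)2 (1.1 equiv), MeCN, rt
Reagents that add atoms: none
Why: In the Saegusa–Ito oxidation divalent palladium forms the C2 palladium enolate from the silyl enol ether and β-hydride elimination from C3 returns the C2=C3 enone, leaving zerovalent palladium, with the regiochemistry fixed by the enol ether.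

Step 11
Reactants: 21 (4S,6S)-6-allyl-6-[(2R)-1-(3,4-dimethoxyphenyl)-1-oxopropan-2-yl]-4-hydroxycyclohex-2-en-1-one
Product: 22 (4S,6S)-6-allyl-6-[(2R)-1-(3,4-dimethoxyphenyl)-1-oxopropan-2-yl]-4-methoxycyclohex-2-en-1-one
Conditions: MeI, Ag2O, 4 Å molecular sieves, CH2Cl2, rt, dark
Reagents that add atoms: iodomethane, CI
Why: Purdie methylation under essentially neutral conditions should etherify the unhindered allylic C4 hydroxyl without enolising the α-methyl aryl ketone, whose hindered carbonyl should not hold the hydroxyl as a bridged hemiketal.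

**Compound list**

1 | 1,4-dioxaspiro[4.5]dec-6-en-8-one | O=C1C=CC2(CC1)OCCO2 | starting material
2 | (S)-1,4-dioxaspiro[4.5]dec-6-en-8-ol | C1C[C@H](O)C=CC12OCCO2 | intermediate
3 | (S)-tert-butyl(1,4-dioxaspiro[4.5]dec-6-en-8-yloxy)dimethylsilane | C1C[C@H](O[Si](C)(C)C(C)(C)C)C=CC12OCCO2 | intermediate
4 | (S)-4-[(tert-butyldimethylsilyl)oxy]cyclohex-2-en-1-one | C1C[C@H](O[Si](C)(C)C(C)(C)C)C=CC1=O | intermediate
5 | tert-butyl bromoacetate | CC(C)(C)OC(=O)CBr | starting material
6 | lithium (S)-4-[(tert-butyldimethylsilyl)oxy]cyclohexa-1,5-dien-1-olate | [Li]OC1=CC[C@H](O[Si](C)(C)C(C)(C)C)C=C1 | intermediate (not isolated)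
7 | tert-butyl 2-[(1R,5S)-5-[(tert-butyldimethylsilyl)oxy]-2-oxocyclohex-3-en-1-yl]acetate (trans) | CC(C)(C)OC(=O)C[C@H]1C[C@H](O[Si](C)(C)C(C)(C)C)C=CC1=O | intermediate
8 | allyl bromide | C=CCBr | starting material
9 | lithium (S)-2-(2-tert-butoxy-2-oxoethyl)-4-[(tert-butyldimethylsilyl)oxy]cyclohexa-1,5-dien-1-olate | [Li]OC1=C(CC(=O)OC(C)(C)C)C[C@H](O[Si](C)(C)C(C)(C)C)C=C1 | intermediate (not isolated)
10 | tert-butyl 2-[(1S,5S)-1-allyl-5-[(tert-butyldimethylsilyl)oxy]-2-oxocyclohex-3-en-1-yl]acetate | C=CC[C@@]1(CC(=O)OC(C)(C)C)C[C@H](O[Si](C)(C)C(C)(C)C)C=CC1=O | intermediate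
11 | 2-[(1S,5S)-1-allyl-5-hydroxy-2-oxocyclohex-3-en-1-yl]acetic acid | C=CC[C@@]1(CC(=O)O)C[C@H](O)C=CC1=O | intermediate (not isolated)
12 | (1S,5S)-5-allyl-2-oxabicyclo[3.3.1]non-7-ene-3,6-dione | C=CC[C@@]1(CC(=O)O2)C[C@H]2C=CC1=O | intermediate
13 | lithium (1S,5S)-5-allyl-6-oxo-2-oxabicyclo[3.3.1]nona-3,7-dien-3-olate | C=CC[C@@]1(C=C(O[Li])O2)C[C@H]2C=CC1=O | intermediate (not isolated)
14 | (1S,4R,5S)-5-allyl-4-methyl-2-oxabicyclo[3.3.1]non-7-ene-3,6-dione (methyl exo) | C=CC[C@@]1([C@@H](C)C(=O)O2)C[C@H]2C=CC1=O | intermediate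
15 | copper (1R,4R,5S)-5-allyl-4-methyl-3-oxo-2-oxabicyclo[3.3.1]non-6-en-6-olate (Ph3P-ligated) | C=CC[C@@]1([C@@H](C)C(=O)O2)C[C@H]2CC=C1O[Cu] | intermediate (not isolated)
16 | (1R,4R,5S)-5-allyl-6-[(tert-butyldimethylsilyl)oxy]-4-methyl-2-oxabicyclo[3.3.1]non-6-en-3-one | C=CC[C@@]1([C@@H](C)C(=O)O2)C[C@H]2CC=C1O[Si](C)(C)C(C)(C)C | intermediate
17 | 4-bromo-1,2-dimethoxybenzene | COc1ccc(Br)cc1OC | starting material
18 | 3,4-dimethoxyphenyllithium | [Li]c1ccc(OC)c(OC)c1 | intermediate (not isolated)
19 | lithium (1R,3S,4R,5S)-5-allyl-6-[(tert-butyldimethylsilyl)oxy]-3-(3,4-dimethoxyphenyl)-4-methyl-2-oxabicyclo[3.3.1]non-6-en-3-olate (aryl exo) | C=CC[C@@]1([C@@H](C)[C@@](O[Li])(c3ccc(OC)c(OC)c3)O2)C[C@H]2CC=C1O[Si](C)(C)C(C)(C)C | intermediate (not isolated)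
20 | (2R)-2-[(1S,5R)-1-allyl-2-[(tert-butyldimethylsilyl)oxy]-5-hydroxycyclohex-2-en-1-yl]-1-(3,4-dimethoxyphenyl)propan-1-one | C=CC[C@@]1([C@@H](C)C(=O)c2ccc(OC)c(OC)c2)C[C@H](O)CC=C1O[Si](C)(C)C(C)(C)C | intermediate
21 | (4S,6S)-6-allyl-6-[(2R)-1-(3,4-dimethoxyphenyl)-1-oxopropan-2-yl]-4-hydroxycyclohex-2-en-1-one | C=CC[C@@]1([C@@H](C)C(=O)c2ccc(OC)c(OC)c2)C[C@H](O)C=CC1=O | intermediate
22 | (4S,6S)-6-allyl-6-[(2R)-1-(3,4-dimethoxyphenyl)-1-oxopropan-2-yl]-4-methoxycyclohex-2-en-1-one | C=CC[C@@]1([C@@H](C)C(=O)c2ccc(OC)c(OC)c2)C[C@H](OC)C=CC1=O | target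

**Summary**

Total steps: 11. Longest linear sequence: 11 steps (from 1; 17 enters at step 9).

Steps most likely to fail:

1. Step 9. The lactolate may collapse before the quench, so that the liberated ketone takes up a second aryllithium or is enolised. Fallback: from 16, Weinreb aminolysis of the lactone (MeNH(OMe)·HCl, i-PrMgCl, THF, −20 °C) should give the hydroxy Weinreb amide F1. O-Methylation before any ketone exists (NaH, MeI, THF, 0 °C) should give the methoxy Weinreb amide F2. Addition of 18 (THF, −78 to 0 °C), whose chelated adduct cannot over-add, should give the methoxy aryl ketone silyl enol ether F3. Saegusa–Ito oxidation (Pd(OAc)2, MeCN) then comes back to the route at 22.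

2. Step 5. Facial selectivity of the quaternising allylation may be poor, since it rests on 1,3-induction from C4 alone, or γ-deprotonation may compete. Fallback: from 7, O-acylation of the enolate (KN(SiMe3)2, allyl chloroformate, THF, −78 °C) should give the allyl enol carbonate F4. Decarboxylative Tsuji allylation with Pd2(dba)3 and (R)-t-BuPHOX (THF, rt) lets the chiral zerovalent palladium catalyst, not the remote C4 group, choose the enolate face, and comes back at 10.

3. Step 7. The amide base or the lactone enolate may add in conjugate fashion to the unmasked enone, or methylation may go twice. Fallback: from 12 the enone is masked first; copper hydride reduction with in situ silylation ([(Ph3P)CuH]6, TBSCl, C6H6/THF) should give the unmethylated silyl enol ether lactone F5. Its enolate is then formed and methylated on the same exo face (LiN(i-Pr)2, THF, −78 °C; MeI), coming back at 16.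

**Further compounds**

F1 | step 9 | (2R)-2-[(1S,5R)-1-allyl-2-[(tert-butyldimethylsilyl)oxy]-5-hydroxycyclohex-2-en-1-yl]-N-methoxy-N-methylpropanamide | C=CC[C@@]1([C@@H](C)C(=O)N(C)OC)C[C@H](O)CC=C1O[Si](C)(C)C(C)(C)C
F2 | step 9 | (2R)-2-[(1S,5R)-1-allyl-2-[(tert-butyldimethylsilyl)oxy]-5-methoxycyclohex-2-en-1-yl]-N-methoxy-N-methylpropanamide | C=CC[C@@]1([C@@H](C)C(=O)N(C)OC)C[C@H](OC)CC=C1O[Si](C)(C)C(C)(C)C
F3 | step 9 | (2R)-2-[(1S,5R)-1-allyl-2-[(tert-butyldimethylsilyl)oxy]-5-methoxycyclohex-2-en-1-yl]-1-(3,4-dimethoxyphenyl)propan-1-one | C=CC[C@@]1([C@@H](C)C(=O)c2ccc(OC)c(OC)c2)C[C@H](OC)CC=C1O[Si](C)(C)C(C)(C)C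
F4 | step 5 | allyl (4S)-2-(2-tert-butoxy-2-oxoethyl)-4-[(tert-butyldimethylsilyl)oxy]cyclohexa-1,5-dien-1-yl carbonate | C=CCOC(=O)OC1=C(CC(=O)OC(C)(C)C)C[C@H](O[Si](C)(C)C(C)(C)C)C=C1
F5 | step 7 | (1R,5S)-5-allyl-6-[(tert-butyldimethylsilyl)oxy]-2-oxabicyclo[3.3.1]non-6-en-3-one | C=CC[C@@]1(CC(=O)O2)C[C@H]2CC=C1O[Si](C)(C)C(C)(C)C
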